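**Retrosynthetic overview**

1. Ring numbering used throughout: cyclohexene C1(CH3)=C2H, C3 (resorcinol ring that carries the chalcone), C4 (aroyl), C5 (2,4-dihydroxyphenyl), C6H2; the target is (3S,4R,5S). The strategy rests on the 1,4-relation of the aroyl-bearing C4 and the methyl-bearing C1: with C3 and C2 between them they are the C3–C4=C5–C6 diene of a 3-aroyl-6-methyl-2-pyranone, and C5–C6 is a styrene.
2. Key disconnection: C4–C5 and C1–C6 by an enantioselective, endo, inverse-demand [4+2] of pyranone 10 with styrene 13 (divalent copper, bis(oxazoline)). It closes the carbocycle and leaves the pyranone O–C(=O) as a temporary bridge from C1 to C4 (lactone 14).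
3. The bridge is expelled as CO2 (14 → dienone 15, only C5 stereogenic). In 14 the endo C5 aryl covers the C2=C3 face anti to the lactone oxygen, so no π-allyl or SN2′ opening of the bridge is relied on. Instead the C3–aryl bond is made by 1,4-addition of an aryl cuprate anti to the C5 aryl, and C4 is set by kinetic protonation.
4. The chalcone enone is added last by a directed aldol/elimination that does not enolise C4. All eight phenols travel as MOM ethers and are freed in one non-protic step.
5. Ring order: the arenes are bought; pyranone ring (step 6) → cyclohexene with lactone bridge (step 9) → bridge removed (step 10).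

Key step: step 9

Assumption: the sense of induction in step 9 is assigned from the square-planar chelate (quadrant) model of the copper bis(oxazoline) complex, which points to the (S,S)-ligand; the mirror-image ligand is taken if the lactone proves to be the enantiomer.

Abbreviations: MOM = CH2OCH3; ArA = 2,4-bis(methoxymethoxy)-3-[(E)-3-methylbut-1-enyl]phenyl; ArB = 2,4-bis(methoxymethoxy)phenyl; TBS = tert-butyldimethylsilyl.

**Route**

Step 1
Reactants: 1 2,4-dihydroxyacetophenone
Product: 2 1-(2,4-dihydroxy-3-iodophenyl)ethanone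
Conditions: I2 (0.4 equiv), HIO3 (0.2 equiv), EtOH/H2O, rt
Reagents that add atoms: iodine, II; iodic acid, OI(=O)=O
Why: Electrophilic aromatic iodination in which HIO3 returns all iodide to the electrophile; the hydrogen-bonded 2-hydroxy ketone localises the ring π-bonds so that C3, between the two hydroxyls, is the site attacked (the same site as in C-allylation and Claisen chemistry of this ketone), and sub-stoichiometric iodine limits a second iodination at C5.

Step 2
Reactants: 2 1-(2,4-dihydroxy-3-iodophenyl)ethanone
Product: 3 1-[3-iodo-2,4-bis(methoxymethoxy)phenyl]ethanone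
Conditions: NaH (2.3 equiv), MOMCl (2.5 equiv), DMF, 0 °C → rt
Reagents that add atoms: chloromethyl methyl ether, COCCl
Why: Williamson-type O-alkylation of both sodium phenoxides (the chelated, iodine-flanked 2-OH needs the preformed salt); MOM ethers survive every basic, organometallic and Lewis-acidic step that follows.

Step 3
Reactants: 4 3-methylbut-1-yne
Product: 5 2-[(E)-3-methylbut-1-enyl]-4,4,5,5-tetramethyl-1,3,2-dioxaborolane
Conditions: pinacolborane (1.05 equiv), Cp2Zr(H)Cl (5 mol %), Et3N (10 mol %), neat, sealed tube, 60 °C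
Reagents that add atoms: pinacolborane, [H]B1OC(C)(C)C(C)(C)O1
Why: Zirconocene hydride-catalysed hydroboration of a terminal alkyne is syn and anti-Markovnikov, which fixes the E geometry of the alkenylboronate.

Step 4
Reactants: 3 1-[3-iodo-2,4-bis(methoxymethoxy)phenyl]ethanone; 5 2-[(E)-3-methylbut-1-enyl]-4,4,5,5-tetramethyl-1,3,2-dioxaborolane
Product: 6 1-(ArA)ethanone
Conditions: Pd(OAc)2 (3 mol %), SPhos (6 mol %), K3PO4 (3 equiv), toluene/H2O 10:1, 80 °C
Reagents that add atoms: none
Why: Suzuki–Miyaura coupling; the dialkylbiarylphosphine handles the doubly ortho-substituted iodide and the alkene geometry is retained.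

Step 5
Reactants: 6 1-(ArA)ethanone
Product: 7 ethyl 3-(ArA)-3-oxopropanoate
Conditions: NaH (2.5 equiv), (EtO)2CO (3 equiv), toluene, 80 °C; AcOH quench
Reagents that add atoms: diethyl carbonate, CCOC(=O)OCC
Why: Crossed Claisen condensation of the methyl ketone enolate with a non-enolisable carbonate, driven to completion by deprotonation of the β-keto ester formed.

Step 6
Reactants: 7 ethyl 3-(ArA)-3-oxopropanoate; 8 (E)-4-methoxybut-3-en-2-one
Product: 10 3-(ArA-carbonyl)-6-methyl-2H-pyran-2-one, via open-chain keto ester 9 (not isolated)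
Conditions: K2CO3 (1.5 equiv), MeCN, 0 °C → rt; then AcOH (3 equiv), toluene, 90 °C (EtOH distilled off)
Reagents that add atoms: none
Why: Addition–elimination of the β-keto ester carbanion on the β-methoxy enone (a Knoevenagel-type condensation with a masked 3-oxobutanal) gives 9, and after acidification the methyl-ketone enol lactonises onto the ester with loss of ethanol (a known 2-pyranone annulation of 1,3-dicarbonyl compounds); lactonisation is done on the neutral enol because the stabilised dienolate does not expel ethoxide.

Step 7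
Reactants: 11 2,4-dihydroxybenzaldehyde
Product: 12 2,4-bis(methoxymethoxy)benzaldehyde
Conditions: NaH (2.3 equiv), MOMCl (2.5 equiv), DMF, 0 °C → rt
Reagents that add atoms: chloromethyl methyl ether, COCCl
Why: Williamson-type O-alkylation of both phenoxides; 12 serves three times (styrene, masked acetyl arene, chalcone aldehyde).

Step 8
Reactants: 12 2,4-bis(methoxymethoxy)benzaldehyde
Product: 13 1-ethenyl-2,4-bis(methoxymethoxy)benzene
Conditions: Ph3PCH3Br (1.3 equiv), KOt-Bu (1.25 equiv), THF, 0 °C → rt; stored cold over BHT
Reagents that add atoms: methyltriphenylphosphonium bromide, C[P+](c1ccccc1)(c1ccccc1)c1ccccc1.[Br-]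
Why: Wittig methylenation of an aryl aldehyde with the non-stabilised ylide.

Step 9
Reactants: 10 3-(ArA-carbonyl)-6-methyl-2H-pyran-2-one; 13 1-ethenyl-2,4-bis(methoxymethoxy)benzene
Product: 14 (1S,4S,8R)-4-(ArA-carbonyl)-8-(ArB)-1-methyl-2-oxabicyclo[2.2.2]oct-5-en-3-one (ArB endo, syn to C5=C6 of the bicycle)
Conditions: Cu(OTf)2 (10 mol %), 2,2′-(propane-2,2-diyl)bis[(4S)-4-tert-butyl-4,5-dihydro-1,3-oxazole] (11 mol %), 4 Å MS, CH2Cl2, −30 → −10 °C, 13 (2 equiv) added slowly; cold work-up, chromatography on Et3N-deactivated silica at 0 °C (any exo isomer removed)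
Reagents that add atoms: none
Why: The divalent copper centre is chelated by the lactone and ketone carbonyls of 10, which lowers the LUMO of the pyranone diene (C3–C6) so that the electron-rich alkene of 13 adds in a suprafacial, asynchronous inverse-electron-demand [4+2], its CH2 bonding to pyranone C6 (ring C1) slightly ahead of the benzylic carbon bonding to pyranone C3 (ring C4). The closest known reaction type is the Lewis acid-catalysed, including copper bis(oxazoline)-catalysed, inverse-demand Diels–Alder reaction of 3-acyl and 3-alkoxycarbonyl 2-pyranones with enol ethers, indenes and electron-rich styrenes, which gives isolable 2-oxabicyclo[2.2.2]oct-5-en-3-ones at low temperature. Both new σ-bonds close the six-membered carbocycle in one cycloaddition, and the former ring O–C(=O) of the pyranone is thereby left as the two-atom bridge of a second six-membered (δ-lactone) ring spanning C1 and C4. The two bridgeheads are set together by the face of the flat chelated pyranone that the tert-butyl groups of the ligand leave open, and C8 (ring C5) by endo approach, the aryl lying under the pyranone C4=C5 bond and therefore anti to the lactone bridge. The step needs regio-, endo- and face selectivity: regiochemistry is secured by polarity (the nucleophilic CH2 of the 2,4-dialkoxystyrene attacks the vinylogous position C6 of the chelated 1,3-dicarbonyl unit and the cation-stabilising benzylic carbon joins the dicarbonyl carbon C3), and endo selectivity by secondary overlap of the aryl with the diene, while an exo adduct from the same face would give the opposite C5 after loss of CO2 and is therefore separated here. Temperatures below 0 °C keep CO2 in the adduct and suppress Lewis acid-induced oligomerisation of the styrene.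

Step 10
Reactants: 14 bridged lactone
Product: 15 (ArA)[(6R)-6-(ArB)-4-methylcyclohexa-1,3-dien-1-yl]methanone (ring C1(CH3)=C2–C3=C4(aroyl), C5 stereocentre kept)
Conditions: toluene, 90 °C, argon, BHT (trace); solution used at once
Reagents that add atoms: none
Why: Thermal retro-[4+2] extrusion of CO2 from the bridged lactone is irreversible through loss of gas and gives the conjugated 2-aroylcyclohexa-1,3-diene; C5 is untouched and the temperature is well below that of 1,5-hydrogen shifts in cyclohexadienes.

Step 11
Reactants: 12 2,4-bis(methoxymethoxy)benzaldehyde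
Product: 16 1-[2,4-bis(methoxymethoxy)phenyl]ethanol (racemic)
Conditions: MeMgBr (1.2 equiv), THF, 0 °C; H2O
Reagents that add atoms: methylmagnesium bromide, C[Mg]Br
Why: Grignard addition to the aldehyde gives the carbinol as a masked acetyl group, whose stereocentre is erased by oxidation in step 15.

Step 12
Reactants: 16 1-[2,4-bis(methoxymethoxy)phenyl]ethanol
Product: 17 tert-butyl{1-[2,4-bis(methoxymethoxy)phenyl]ethoxy}dimethylsilane
Conditions: TBSCl (1.2 equiv), imidazole (2 equiv), DMF, rt
Reagents that add atoms: tert-butyldimethylsilyl chloride, CC(C)(C)[Si](C)(C)Cl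
Why: Silylation of the secondary alcohol gives an ether that tolerates butyllithium and the cuprate.

Step 13
Reactants: 17 tert-butyl{1-[2,4-bis(methoxymethoxy)phenyl]ethoxy}dimethylsilane; 15 dienone
Product: 19 trimethylsilyl enol ether of the 1,4-adduct [ring C3 (S) carries 2,6-bis(methoxymethoxy)-3-(1-TBSO-ethyl)phenyl trans to the C5 (R) ArB group; C4=C(OSiMe3)ArA exocyclic; two carbinol epimers], via aryllithium 18 (not isolated)
Conditions: 17 (2.2 equiv), n-BuLi (2.1 equiv), THF, 0 °C, 1 h; CuI (1.1 equiv), −40 °C; Me3SiCl (3 equiv) then 15 (1 equiv), −78 → −30 °C; aq. NH4Cl/NH3 (pH 8), 0 °C; filtration through Et3N-treated silica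
Reagents that add atoms: chlorotrimethylsilane, C[Si](C)(C)Cl
Why: Directed ortho-lithiation between the two MOM ethers and chlorosilane-accelerated organocuprate 1,4-addition to the aryl dienone (precedent: additions of 2,6-dialkoxyaryl cuprates to cyclohexenones in cannabinoid synthesis); the δ-carbon C1 is fully substituted so 1,6-addition is blocked, and A(1,2) strain with the C4 aroyl group holds the C5 aryl pseudo-axial so that the new aryl enters C3 on the opposite face (3,5-trans), while the enolate is stored as the silyl enol ether with C4 still undefined.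

Step 14
Reactants: 19 trimethylsilyl enol ether
Product: 21 (3S,4R,5S)-carbinol: ring C3 carries 3-(1-hydroxyethyl)-2,6-bis(methoxymethoxy)phenyl cis to the C4 ArA-carbonyl group and trans to the C5 ArB group (two carbinol epimers), via silyl ether ketone 20 (not isolated)
Conditions: Bu4NF (1.1 equiv)/AcOH (2 equiv), THF, −78 °C; then Bu4NF (2 equiv)/AcOH (2 equiv), rt
Reagents that add atoms: none
Why: Fluoride cleaves the enol O–Si bond and the enolate is protonated by acetic acid under kinetic control (desilylative protonation): A(1,3) strain keeps both flanking aryl groups axial and the proton enters C4 anti to the larger, doubly ortho-substituted C3 aryl, which places the aroyl group cis to C3 and trans to C5 as in the target, after which the same buffered reagent at room temperature removes the TBS ether without re-enolising the hindered ketone.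

Step 15
Reactants: 21 carbinol
Product: 22 (3S,4R,5S)-methyl ketone: ring C3 carries 3-acetyl-2,6-bis(methoxymethoxy)phenyl (single diastereomer)
Conditions: Dess–Martin periodinane (1.5 equiv), NaHCO3 (4 equiv), CH2Cl2, 0 °C → rt
Reagents that add atoms: none
Why: Dess–Martin oxidation of the benzylic secondary alcohol under buffered, non-enolising conditions gives the aryl methyl ketone and removes the extra stereocentre.

Step 16
Reactants: 22 methyl ketone; 12 2,4-bis(methoxymethoxy)benzaldehyde
Product: 25 octakis-MOM ether of Artonin C [(E)-chalcone], via aldol adduct 23 (not isolated), via mesylate 24 (not isolated)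
Conditions: LiN(SiMe3)2 (1.05 equiv), THF, −78 °C; 12 (1.2 equiv), −78 °C; MsCl (1.5 equiv), −78 → 0 °C; Et3N (4 equiv), 0 °C → rt
Reagents that add atoms: none
Why: Directed aldol addition followed by mesylation and E1cB elimination gives the E-enone; the amide base deprotonates only the unhindered methyl ketone, so the hydroxide conditions of a Claisen–Schmidt condensation, which could epimerise C4, are avoided.

Step 17
Reactants: 25 octakis-MOM ether
Product: 27 Artonin C, via octakis(trimethylsilyl) ether 26 (not isolated)
Conditions: Me3SiOTf (16 equiv), 2,2′-bipyridyl (24 equiv), MeCN, 0 °C → rt; then H2O, rt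
Reagents that add atoms: none
Why: Silyl triflate/2,2′-bipyridyl cleavage of aryl MOM ethers (the methoxymethyl unit is taken up by bipyridyl and the phenols emerge as silyl ethers that hydrolyse on adding water) avoids protic acid, which could add a phenol to the cyclohexene, ketalise the cis C3/C4 pair or close the 2′-hydroxychalcone to a flavanone.

**Compound list**

1 | 2,4-dihydroxyacetophenone | CC(=O)c1ccc(O)cc1O | starting material
2 | 1-(2,4-dihydroxy-3-iodophenyl)ethanone | CC(=O)c1ccc(O)c(I)c1O | intermediate
3 | 1-[3-iodo-2,4-bis(methoxymethoxy)phenyl]ethanone | CC(=O)c1ccc(OCOC)c(I)c1OCOC | intermediate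
4 | 3-methylbut-1-yne | CC(C)C#C | starting material
5 | 2-[(E)-3-methylbut-1-enyl]-4,4,5,5-tetramethyl-1,3,2-dioxaborolane | CC(C)/C=C/B1OC(C)(C)C(C)(C)O1 | intermediate
6 | 1-[2,4-bis(methoxymethoxy)-3-[(E)-3-methylbut-1-enyl]phenyl]ethanone | CC(=O)c1ccc(OCOC)c(/C=C/C(C)C)c1OCOC | intermediate
7 | ethyl 3-[2,4-bis(methoxymethoxy)-3-[(E)-3-methylbut-1-enyl]phenyl]-3-oxopropanoate | CCOC(=O)CC(=O)c1ccc(OCOC)c(/C=C/C(C)C)c1OCOC | intermediate
8 | (E)-4-methoxybut-3-en-2-one | CO/C=C/C(C)=O | starting material
9 | ethyl 2-(ArA-carbonyl)-5-oxohex-2-enoate (E/Z, in equilibrium with its dienol; not isolated) | CCOC(=O)C(=CCC(C)=O)C(=O)c1ccc(OCOC)c(/C=C/C(C)C)c1OCOC | intermediate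
10 | 3-(ArA-carbonyl)-6-methyl-2H-pyran-2-one | Cc1ccc(C(=O)c2ccc(OCOC)c(/C=C/C(C)C)c2OCOC)c(=O)o1 | intermediate
11 | 2,4-dihydroxybenzaldehyde | O=Cc1ccc(O)cc1O | starting material
12 | 2,4-bis(methoxymethoxy)benzaldehyde | O=Cc1ccc(OCOC)cc1OCOC | intermediate
13 | 1-ethenyl-2,4-bis(methoxymethoxy)benzene | C=Cc1ccc(OCOC)cc1OCOC | intermediate
14 | (1S,4S,8R)-4-(ArA-carbonyl)-8-(ArB)-1-methyl-2-oxabicyclo[2.2.2]oct-5-en-3-one | C[C@]12C=C[C@](C(=O)c3ccc(OCOC)c(/C=C/C(C)C)c3OCOC)(C(=O)O1)[C@@H](c3ccc(OCOC)cc3OCOC)C2 | intermediate
15 | (ArA)[(6R)-6-(ArB)-4-methylcyclohexa-1,3-dien-1-yl]methanone | CC1=CC=C(C(=O)c2ccc(OCOC)c(/C=C/C(C)C)c2OCOC)[C@@H](c2ccc(OCOC)cc2OCOC)C1 | intermediate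
16 | 1-[2,4-bis(methoxymethoxy)phenyl]ethanol (racemic) | CC(O)c1ccc(OCOC)cc1OCOC | intermediate
17 | tert-butyl{1-[2,4-bis(methoxymethoxy)phenyl]ethoxy}dimethylsilane | CC(O[Si](C)(C)C(C)(C)C)c1ccc(OCOC)cc1OCOC | intermediate
18 | [2,6-bis(methoxymethoxy)-3-(1-TBSO-ethyl)phenyl]lithium (not isolated) | CC(O[Si](C)(C)C(C)(C)C)c1ccc(OCOC)c([Li])c1OCOC | intermediate
19 | trimethylsilyl enol ether of the 1,4-adduct, (3S,5R), carbinol epimers | CC1=C[C@H](c2c(OCOC)ccc(C(C)O[Si](C)(C)C(C)(C)C)c2OCOC)C(=C(O[Si](C)(C)C)c2ccc(OCOC)c(/C=C/C(C)C)c2OCOC)[C@@H](c2ccc(OCOC)cc2OCOC)C1 | intermediate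
20 | (3S,4R,5S)-ketone with TBS-protected carbinol (not isolated) | CC1=C[C@H](c2c(OCOC)ccc(C(C)O[Si](C)(C)C(C)(C)C)c2OCOC)[C@H](C(=O)c2ccc(OCOC)c(/C=C/C(C)C)c2OCOC)[C@@H](c2ccc(OCOC)cc2OCOC)C1 | intermediate
21 | (3S,4R,5S)-ketone with free 1-hydroxyethyl group | CC1=C[C@H](c2c(OCOC)ccc(C(C)O)c2OCOC)[C@H](C(=O)c2ccc(OCOC)c(/C=C/C(C)C)c2OCOC)[C@@H](c2ccc(OCOC)cc2OCOC)C1 | intermediate
22 | (3S,4R,5S)-diketone with 3-acetyl-2,6-bis(methoxymethoxy)phenyl at C3 | CC1=C[C@H](c2c(OCOC)ccc(C(C)=O)c2OCOC)[C@H](C(=O)c2ccc(OCOC)c(/C=C/C(C)C)c2OCOC)[C@@H](c2ccc(OCOC)cc2OCOC)C1 | intermediate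
23 | β-hydroxy ketone (aldol adduct, formed as lithium alkoxide; not isolated) | CC1=C[C@H](c2c(OCOC)ccc(C(=O)CC(O)c3ccc(OCOC)cc3OCOC)c2OCOC)[C@H](C(=O)c2ccc(OCOC)c(/C=C/C(C)C)c2OCOC)[C@@H](c2ccc(OCOC)cc2OCOC)C1 | intermediate
24 | β-mesyloxy ketone (not isolated) | CC1=C[C@H](c2c(OCOC)ccc(C(=O)CC(OS(C)(=O)=O)c3ccc(OCOC)cc3OCOC)c2OCOC)[C@H](C(=O)c2ccc(OCOC)c(/C=C/C(C)C)c2OCOC)[C@@H](c2ccc(OCOC)cc2OCOC)C1 | intermediate
25 | Artonin C octakis(methoxymethyl) ether | CC1=C[C@H](c2c(OCOC)ccc(C(=O)/C=C/c3ccc(OCOC)cc3OCOC)c2OCOC)[C@H](C(=O)c2ccc(OCOC)c(/C=C/C(C)C)c2OCOC)[C@@H](c2ccc(OCOC)cc2OCOC)C1 | intermediate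
26 | Artonin C octakis(trimethylsilyl) ether (not isolated) | CC1=C[C@H](c2c(O[Si](C)(C)C)ccc(C(=O)/C=C/c3ccc(O[Si](C)(C)C)cc3O[Si](C)(C)C)c2O[Si](C)(C)C)[C@H](C(=O)c2ccc(O[Si](C)(C)C)c(/C=C/C(C)C)c2O[Si](C)(C)C)[C@@H](c2ccc(O[Si](C)(C)C)cc2O[Si](C)(C)C)C1 | intermediate
27 | Artonin C, (3S,4R,5S) | CC1=C[C@H](c2c(O)ccc(C(=O)/C=C/c3ccc(O)cc3O)c2O)[C@H](C(=O)c2ccc(O)c(/C=C/C(C)C)c2O)[C@@H](c2ccc(O)cc2O)C1 | target

**Step count and risks**

Total step count: 17. Longest linear sequence: 12 steps (1 → 2 → 6 → 7 → 10 → 14 → 15 → 19 → 21 → 22 → 25 → 27; steps 1, 2, 4, 5, 6, 9, 10, 13, 14, 15, 16, 17).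

The three steps most likely to fail:

Step 9 (key cycloaddition). The hindered, 6-substituted 3-aroylpyranone may react too slowly at the temperatures at which the dialkoxystyrene survives the Lewis acid (cationic oligomerisation), or the catalyst may discriminate the pyranone faces or endo/exo approach poorly. The fallback gives up catalytic induction: it sets out from 10 and 13 and runs the cycloaddition without any Lewis acid under 12–15 kbar in CH2Cl2 at room temperature, a known way to combine electron-poor 2-pyranones with alkenes while CO2 is retained. This gives the racemic endo lactone, that is 14 together with the enantiomeric lactone F1. Heating in toluene at 90 °C gives the racemic dienone, 15 together with the enantiomeric dienone F2. Preparative chromatography on a chiral stationary phase then delivers 15, where the route is rejoined.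

Step 13 (aryl transfer to C3). Transfer of the doubly ortho-substituted aryl group from copper to the α-branched dienone may be sluggish, and enolisation of the dienone or attack at the wrong terminus may take over. The fallback changes the metal and the mechanism: it sets out from 17 and 15, lithiates 17 to 18 as before and transmetallates with ZnCl2 to the arylzinc chloride F3. A Ni(acac)2-catalysed conjugate addition in the presence of Me3SiCl (THF/NMP, −30 → 0 °C), a known method for hindered enones, then gives the silyl enol ether 19 directly, where the route is rejoined.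

Step 14 (protonation at C4). Both faces of the enolate carbon are flanked by an axial aryl group, so facial discrimination in the kinetic protonation may be poor. Simple conformational analysis does not show a clear thermodynamic preference between the two C4 epimers, which is why the main route uses kinetic control and avoids later enolisation. The fallback switches to thermodynamic control with recycling: it sets out from 19, cleaves the enol ether with K2CO3/MeOH and equilibrates with NaOMe (0.3 equiv) in MeOH/THF at 40 °C, giving 20 in equilibrium with the C4-epimeric ketone F4. Ketone 20 is separated, and F4 is returned to 19 with KN(SiMe3)2/Me3SiCl for another pass. The route is rejoined at 20, which is desilylated with Bu4NF/AcOH as in the second half of step 14.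

**Further compounds**

F1 | step 9 | enantiomer of lactone 14, (1R,4R,8S) | C[C@@]12C=C[C@@](C(=O)c3ccc(OCOC)c(/C=C/C(C)C)c3OCOC)(C(=O)O1)[C@H](c3ccc(OCOC)cc3OCOC)C2
F2 | step 9 | enantiomer of dienone 15, (6S) | CC1=CC=C(C(=O)c2ccc(OCOC)c(/C=C/C(C)C)c2OCOC)[C@H](c2ccc(OCOC)cc2OCOC)C1
F3 | step 13 | [2,6-bis(methoxymethoxy)-3-(1-TBSO-ethyl)phenyl]zinc chloride | CC(O[Si](C)(C)C(C)(C)C)c1ccc(OCOC)c([Zn]Cl)c1OCOC
F4 | step 14 | C4 epimer of ketone 20, (3S,4S,5S) | CC1=C[C@H](c2c(OCOC)ccc(C(C)O[Si](C)(C)C(C)(C)C)c2OCOC)[C@@H](C(=O)c2ccc(OCOC)c(/C=C/C(C)C)c2OCOC)[C@@H](c2ccc(OCOC)cc2OCOC)C1
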